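**Plan**

1. Retrosynthesis: the ten benzyl ethers are removed and an oxygen is put back at C5 of the central dihydrobenzofuran (dihydrobenzofuran 1). Its O1–C2 and C3a–C3 bonds are then cut together, giving quinone 17 (which carries the complete oxolane) and 4-hydroxystilbene 32 (which carries the complete dihydrobenzofuran 2).
2. Two features allow this. C2 bears a 4-hydroxyphenyl ring (ring P1), so the C2=C3 alkene is a vinylogous enol: C3 is nucleophilic and C2 becomes the carbon of a para-quinone methide. The resorcinol ring of dihydrobenzofuran 1 has C5–H para to O1, so it can enter as a 2-benzyloxy-1,4-benzoquinone in which only the future C3a is open; the extra C5 oxygen is removed later through its triflate.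
3. Oxolane: cut C2'–O/C5'–O (cationic closure of a 1,4-diol), the two aryl–carbinol bonds (aryl Grignard) and C3'–C4' (iridium/isothiourea allylation of an arylacetic ester).
4. Dihydrobenzofuran 2: cut C2''–C3'' (rhodium carbene C–H insertion) and the stilbene C–C bond (Heck reaction).
5. Forward order: oxolane, then its quinone; dihydrobenzofuran 2, then its stilbene; dihydrobenzofuran 1 is formed last by the union, followed by deoxygenation and global hydrogenolysis.
6. Stereochemistry: C3'/C4' from the two catalysts of the allylation; C2'/C5' from thermodynamic ring closure; C3'' from the chiral rhodium carboxylate and C2'' from acid equilibration; C3 from a chiral phosphoric acid and C2 from trans-selective ring closure.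

Key step: step 21

Remark on structure: the target is taken exactly as written. Dihydrobenzofuran 1 is (2S,3S); dihydrobenzofuran 2 is (2R,3R), fused to ring A with its free hydroxyl at C7'' next to the ring oxygen; the oxolane is (2'R,3'S,4'R,5'S), that is 2',3'-trans, 3',4'-cis, 4',5'-trans.
Remark on catalysts: the catalyst enantiomers named in steps 7 and 18 are the expected ones. Both steps are reagent-controlled, so the antipode is used if a model reaction shows the opposite sense. Step 21 is also reagent-controlled, and its sense of induction is assigned from a model reaction.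

**Part A – oxolane quinone**

Step 1
Reactants: 1 3,5-dihydroxybenzaldehyde
Product: 2 3-(benzyloxy)-5-hydroxybenzaldehyde
Conditions: BnBr (1.0 equiv), K2CO3 (1.0 equiv), DMF, 23 °C; mono-ether separated from diol and bis-ether
Reagents that add atoms: benzyl bromide, BrCc1ccccc1
Why: Williamson etherification of one of two equivalent phenols under stoichiometric control should give the mono-benzyl ether, which differentiates the two oxygens of the future benzenoid ring of dihydrobenzofuran 1.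

Step 2
Reactants: 2 3-(benzyloxy)-5-hydroxybenzaldehyde
Product: 3 3-(benzyloxy)-5-[(triisopropylsilyl)oxy]benzaldehyde
Conditions: iPr3SiCl, imidazole, DMF, 23 °C
Reagents that add atoms: triisopropylsilyl chloride, CC(C)[Si](Cl)(C(C)C)C(C)C
Why: Silylation of the remaining phenol should give an aryl silyl ether that survives bases, hydrides, Grignard reagents and mild acid and is cleaved by fluoride in the presence of benzyl ethers.

Step 3
Reactants: 3 silyl-protected aldehyde
Product: 4 ethyl (E)-3-{3-(benzyloxy)-5-[(triisopropylsilyl)oxy]phenyl}prop-2-enoate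
Conditions: (EtO)2P(O)CH2CO2Et, NaH, THF, 0 to 23 °C
Reagents that add atoms: triethyl phosphonoacetate, CCOC(=O)CP(=O)(OCC)OCC
Why: Horner–Wadsworth–Emmons olefination of an aryl aldehyde with a stabilized phosphonate should give the E-cinnamate.

Step 4
Reactants: 4 cinnamate ester
Product: 5 (E)-3-{3-(benzyloxy)-5-[(triisopropylsilyl)oxy]phenyl}prop-2-en-1-ol
Conditions: iBu2AlH (2.2 equiv), CH2Cl2, −78 °C
Reagents that add atoms: none
Why: 1,2-Reduction of the enoate with diisobutylaluminium hydride should give the cinnamyl alcohol without touching the alkene.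

Step 5
Reactants: 5 cinnamyl alcohol
Product: 6 tert-butyl (E)-3-{3-(benzyloxy)-5-[(triisopropylsilyl)oxy]phenyl}prop-2-en-1-yl carbonate
Conditions: Boc2O, DMAP (10 mol %), CH2Cl2, 23 °C
Reagents that add atoms: di-tert-butyl dicarbonate, CC(C)(C)OC(=O)OC(=O)OC(C)(C)C
Why: Acylation of the primary allylic alcohol should give the linear tert-butyl carbonate, the standard electrophile for iridium-catalysed allylic substitution.

Step 6
Reactants: 7 3,5-bis(benzyloxy)phenylacetic acid
Product: 8 pentafluorophenyl 3,5-bis(benzyloxy)phenylacetate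
Conditions: C6F5OH, DCC, CH2Cl2, 0 to 23 °C
Reagents that add atoms: pentafluorophenol, Oc1c(F)c(F)c(F)c(F)c1F
Why: Carbodiimide esterification should give the activated aryl ester needed for isothiourea (C1-ammonium enolate) catalysis.

Step 7
Reactants: 6 allylic carbonate; 8 pentafluorophenyl ester
Product: 10 (2R,3S)-2-[3,5-bis(benzyloxy)phenyl]-3-{3-(benzyloxy)-5-[(triisopropylsilyl)oxy]phenyl}-N-methoxy-N-methylpent-4-enamide, via pentafluorophenyl ester 9 (not isolated)
Conditions: [Ir(cod)Cl]2 (2 mol %), (R,R,R)-binaphthol-derived N,N-bis(1-phenylethyl)phosphoramidite (4 mol %, cyclometalated), (R)-benzotetramisole (10 mol %), iPr2NEt, THF, 23 °C; then MeNHOMe·HCl, iPr2NEt, 23 °C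
Reagents that add atoms: N,O-dimethylhydroxylamine hydrochloride, CNOC.Cl
Why: Stereodivergent dual catalysis (branched-selective iridium allylic substitution with an isothiourea-bound ammonium enolate of an aryl acetic ester) should form the C3'–C4' bond, the allyl-iridium complex fixing the centre that bears the silyloxyaryl ring and the isothiourea fixing the α-centre; aminolysis of the active ester then gives the Weinreb amide.

Step 8
Reactants: 10 Weinreb amide
Product: 11 (2R,3S)-2-[3,5-bis(benzyloxy)phenyl]-3-{3-(benzyloxy)-5-[(triisopropylsilyl)oxy]phenyl}-N-methoxy-N-methyl-4-oxobutanamide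
Conditions: K2OsO4·2H2O (2 mol %), NaIO4, 2,6-lutidine, dioxane/H2O, 23 °C; used at once
Reagents that add atoms: sodium periodate, [Na+].[O-]I(=O)(=O)=O; water, O
Why: Lemieux–Johnson cleavage of the terminal alkene should give the aldehyde without oxidising the electron-rich arenes, which ozone would endanger.

Step 9
Reactants: 11 aldehyde amide; 12 4-(benzyloxy)phenylmagnesium bromide (commercial THF solution)
Product: 13 (2R,3S)-1,4-bis[4-(benzyloxy)phenyl]-2-[3,5-bis(benzyloxy)phenyl]-3-{3-(benzyloxy)-5-[(triisopropylsilyl)oxy]phenyl}-4-hydroxybutan-1-one (both C4 epimers; in equilibrium with its cyclic hemiketal)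
Conditions: 12 (3.5 equiv), THF, −78 °C then 0 °C; aq. NH4Cl
Reagents that add atoms: none
Why: Grignard addition to the aldehyde at low temperature and then to the Weinreb amide (stable chelate, no over-addition) should install both 4-benzyloxyphenyl carbinol carbons in one operation; the new carbinol centre is not controlled and is reset in step 10.

Step 10
Reactants: 13 hydroxy ketone
Product: 15 (2R,3S,4R,5S)-2,5-bis[4-(benzyloxy)phenyl]-4-[3,5-bis(benzyloxy)phenyl]-3-{3-(benzyloxy)-5-[(triisopropylsilyl)oxy]phenyl}oxolane, via tetraaryl butane-1,4-diol 14 (not isolated)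
Conditions: NaBH4, CeCl3·7H2O, THF/MeOH, −40 °C; crude diol then TsOH·H2O (cat.), CH2Cl2, 0 to 23 °C until the isomer ratio no longer changes
Reagents that add atoms: none
Why: Luche-type reduction followed by acid-catalysed cyclodehydration (SN1 through 4-benzyloxybenzyl cations, reversible at both benzylic ether carbons) should converge on the isomer with each 2/5-aryl group trans to its neighbour, so C2' and C5' are set under thermodynamic control relative to the fixed cis C3'/C4' pair.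

Step 11
Reactants: 15 silyl-protected oxolane
Product: 16 3-(benzyloxy)-5-{(2R,3S,4R,5S)-2,5-bis[4-(benzyloxy)phenyl]-4-[3,5-bis(benzyloxy)phenyl]oxolan-3-yl}phenol
Conditions: Bu4NF, THF, 0 °C
Reagents that add atoms: none
Why: Fluoride cleavage of the aryl silyl ether should release the single phenol and leave all benzyl ethers untouched.

Step 12
Reactants: 16 phenol
Product: 17 2-(benzyloxy)-6-{(2R,3S,4R,5S)-2,5-bis[4-(benzyloxy)phenyl]-4-[3,5-bis(benzyloxy)phenyl]oxolan-3-yl}cyclohexa-2,5-diene-1,4-dione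
Conditions: (KSO3)2NO (potassium nitrosodisulfonate, 2.5 equiv), KH2PO4 buffer, methyltrioctylammonium chloride, CH2Cl2/H2O, 23 °C
Reagents that add atoms: potassium nitrosodisulfonate, [K+].[K+].[O]N(S(=O)(=O)[O-])S(=O)(=O)[O-]
Why: Teuber oxidation of a phenol with a free para position should give the para-quinone; the new oxygen (between the benzyloxy group and the oxolane) is the temporary one that ends at C5 of dihydrobenzofuran 1.

**Part B – stilbene carrying dihydrobenzofuran 2**

Step 13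
Reactants: 18 3-(benzyloxy)-2-hydroxybenzaldehyde
Product: 19 3-(benzyloxy)-5-bromo-2-hydroxybenzaldehyde
Conditions: N-bromosuccinimide, MeCN, 0 °C
Reagents that add atoms: N-bromosuccinimide, O=C1CCC(=O)N1Br
Why: Electrophilic bromination should occur para to the free phenol (meta to the formyl group), placing the handle for the later stilbene on ring A.

Step 14
Reactants: 19 bromophenol aldehyde; 20 4-(benzyloxy)benzyl chloride
Product: 21 3-(benzyloxy)-2-{[4-(benzyloxy)phenyl]methoxy}-5-bromobenzaldehyde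
Conditions: K2CO3, KI (cat.), DMF, 60 °C
Reagents that add atoms: none
Why: Williamson etherification should install the benzylic ether whose CH2 becomes C2'' and whose aryl group becomes the C2'' 4-oxyphenyl ring.

Step 15
Reactants: 21 aldehyde; 22 1-bromo-3,5-bis(benzyloxy)benzene
Product: 24 [3,5-bis(benzyloxy)phenyl][3-(benzyloxy)-2-{[4-(benzyloxy)phenyl]methoxy}-5-bromophenyl]methanol (racemic), via arylmagnesium bromide 23 (not isolated)
Conditions: 22, Mg, I2 (cat.), THF, 40 °C; then 21, THF, −78 to 0 °C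
Reagents that add atoms: none
Why: Grignard addition to the aldehyde should give the diaryl carbinol; the aryl bromide of 21 does not exchange under these conditions.

Step 16
Reactants: 24 diaryl carbinol
Product: 25 [3,5-bis(benzyloxy)phenyl][3-(benzyloxy)-2-{[4-(benzyloxy)phenyl]methoxy}-5-bromophenyl]methanone
Conditions: Dess–Martin periodinane, NaHCO3, CH2Cl2, 23 °C
Reagents that add atoms: none
Why: Dess–Martin oxidation of the benzhydrol should give the benzophenone under neutral conditions.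

Step 17
Reactants: 25 benzophenone
Product: 26 hydrazone of 25
Conditions: N2H4·H2O (excess), AcOH (cat.), EtOH, 80 °C
Reagents that add atoms: hydrazine hydrate, NN.O
Why: Condensation of the diaryl ketone with hydrazine should give the free hydrazone, the precursor of a donor/donor diazo compound.

Step 18
Reactants: 26 hydrazone
Product: 28 (2S,3R)-7-(benzyloxy)-2-[4-(benzyloxy)phenyl]-3-[3,5-bis(benzyloxy)phenyl]-5-bromo-2,3-dihydro-1-benzofuran, via diaryldiazomethane 27 (not isolated)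
Conditions: MnO2, CH2Cl2, 0 °C, filtration; then dirhodium tetrakis[(R)-N-phthaloyl-(1-adamantyl)glycinate], Rh2(R-PTAD)4 (1 mol %), CH2Cl2, −40 to 0 °C
Reagents that add atoms: none
Why: Enantioselective intramolecular 1,5-C–H insertion of a donor/donor rhodium carbene into the benzylic ether C–H should close dihydrobenzofuran 2, with C3'' set by the chiral carboxylate ligands and the 2,3-cis isomer expected from the concerted insertion.

Step 19
Reactants: 28 cis-dihydrobenzofuran
Product: 29 (2R,3R)-7-(benzyloxy)-2-[4-(benzyloxy)phenyl]-3-[3,5-bis(benzyloxy)phenyl]-5-bromo-2,3-dihydro-1-benzofuran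
Conditions: CF3CO2H (10 vol %), CH2Cl2, 0 °C, short reaction time
Reagents that add atoms: none
Why: Reversible acid-induced opening of the benzylic C2''–O bond (4-benzyloxybenzyl cation) and reclosure should epimerise C2'' to the more stable 2,3-trans isomer while C3'' stays untouched.

Step 20
Reactants: 29 aryl bromide; 30 4-acetoxystyrene
Product: 32 4-[(E)-2-{(2R,3R)-7-(benzyloxy)-2-[4-(benzyloxy)phenyl]-3-[3,5-bis(benzyloxy)phenyl]-2,3-dihydro-1-benzofuran-5-yl}ethenyl]phenol, via aryl acetate 31 (not isolated)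
Conditions: Pd(OAc)2 (5 mol %), P(o-tol)3, Et3N, DMF, 100 °C; then K2CO3, MeOH, 23 °C
Reagents that add atoms: none
Why: Heck reaction of the aryl bromide with the styrene should give the E-stilbene, and methanolysis of the acetate frees the one phenol that the key step needs.

**Part C – union and end game**

Step 21
Reactants: 17 oxolane quinone; 32 4-hydroxystilbene
Product: 34 nona-O-benzyl-5-hydroxy derivative of the target (free hydroxyls on ring P1 and at C5 of dihydrobenzofuran 1), via quinone methide hydroquinone 33 (not isolated)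
Conditions: 3,3'-bis(2,4,6-triisopropylphenyl)-1,1'-binaphthyl-2,2'-diyl hydrogen phosphate (10 mol %) of the handedness that delivers the drawn C3 configuration, 4 Å molecular sieves, CH2Cl2, −20 to 0 °C, argon, dark; the N-triflyl phosphoramide analogue of the appropriate hand if the quinone is sluggish
Reagents that add atoms: none
Why: Proposed new method: the phosphoric acid is expected to hydrogen-bond the quinone at its C1 carbonyl (flanked by the benzyloxy group) while its phosphoryl oxygen accepts the phenolic O–H of 32, so that the 4-hydroxystilbene reacts as a vinylogous enol through C3 at C5 of the quinone and gives, after enolisation, hydroquinone para-quinone methide 33. The hydroquinone oxygen that was the C4 carbonyl then adds to the quinone methide carbon C2 in a 5-exo-trig oxa-1,6-addition, which closes the furan ring and rearomatises ring P1. The closest known reactions are the Lewis-acid promoted formal [3+2] cycloaddition of 2-alkoxy-1,4-benzoquinones with propenylbenzenes and the chiral phosphoric acid catalysed [3+2] reactions of quinone monoimines with hydroxystyrenes and vinylindoles. C3 is set in the C–C bond formation by the catalyst, which selects the alkene face inside the doubly hydrogen-bonded assembly, and C2 is set in the ring closure, trans to the C3 aryl group on steric grounds and correctable by reversible ring opening. The step needs site selectivity on both partners: the free para-hydroxyl of ring P1 (every other phenol is a benzyl ether) makes C3 the nucleophilic carbon and C2 the oxygen acceptor, and on the quinone C6 carries the oxolane and C3 is the α-carbon of the vinylogous ester, so C5 is the only electrophilic position and the C4 oxygen the only one that can close a five-membered ring.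

Step 22
Reactants: 34 bis-phenol
Product: 35 deca-O-benzyl-5-hydroxy derivative of the target (free hydroxyl only at C5 of dihydrobenzofuran 1)
Conditions: BnBr (1.05 equiv), K2CO3, acetone, 23 °C
Reagents that add atoms: benzyl bromide, BrCc1ccccc1
Why: Williamson etherification should select the unhindered phenol of ring P1 over the C5 hydroxyl, which is flanked by the benzyloxy group and the oxolane.

Step 23
Reactants: 35 hindered phenol
Product: 36 C5 trifluoromethanesulfonate of 35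
Conditions: Tf2O, pyridine, CH2Cl2, −20 to 0 °C
Reagents that add atoms: trifluoromethanesulfonic anhydride, O=S(=O)(OS(=O)(=O)C(F)(F)F)C(F)(F)F
Why: Sulfonylation of the remaining phenol should turn the temporary C5 oxygen into a leaving group for reduction.

Step 24
Reactants: 36 aryl triflate
Product: 37 deca-O-benzyl derivative of the target
Conditions: Pd(OAc)2 (10 mol %), 1,1'-bis(diphenylphosphino)ferrocene Fe(C5H4PPh2)2 (12 mol %), HCO2H, Et3N, DMF, 80 °C
Reagents that add atoms: none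
Why: Palladium-catalysed formate reduction of the aryl triflate should replace the temporary oxygen by hydrogen and leave benzyl ethers and the cyclic benzylic ethers intact.

Step 25
Reactants: 37 deca-O-benzyl derivative of the target
Product: 38 target
Conditions: H2 (1 atm), Pd(OH)2 on carbon, THF/MeOH, 23 °C
Reagents that add atoms: none
Why: Neutral hydrogenolysis of the ten benzyl aryl ethers should release the target without acid, to which the oxolane is sensitive; no stereocentre is involved.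

**Compound list**

1 | 3,5-dihydroxybenzaldehyde | O=Cc1cc(O)cc(O)c1 | starting material
2 | 3-(benzyloxy)-5-hydroxybenzaldehyde | O=Cc1cc(O)cc(OCc2ccccc2)c1 | intermediate
3 | 3-(benzyloxy)-5-[(triisopropylsilyl)oxy]benzaldehyde | O=Cc1cc(OCc2ccccc2)cc(O[Si](C(C)C)(C(C)C)C(C)C)c1 | intermediate
4 | ethyl (E)-3-{3-(benzyloxy)-5-[(triisopropylsilyl)oxy]phenyl}prop-2-enoate | CCOC(=O)/C=C/c1cc(OCc2ccccc2)cc(O[Si](C(C)C)(C(C)C)C(C)C)c1 | intermediate
5 | (E)-3-{3-(benzyloxy)-5-[(triisopropylsilyl)oxy]phenyl}prop-2-en-1-ol | OC/C=C/c1cc(OCc2ccccc2)cc(O[Si](C(C)C)(C(C)C)C(C)C)c1 | intermediate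
6 | tert-butyl (E)-3-{3-(benzyloxy)-5-[(triisopropylsilyl)oxy]phenyl}prop-2-en-1-yl carbonate | CC(C)(C)OC(=O)OC/C=C/c1cc(OCc2ccccc2)cc(O[Si](C(C)C)(C(C)C)C(C)C)c1 | intermediate
7 | 3,5-bis(benzyloxy)phenylacetic acid | OC(=O)Cc1cc(OCc2ccccc2)cc(OCc2ccccc2)c1 | starting material
8 | pentafluorophenyl 3,5-bis(benzyloxy)phenylacetate | O=C(Cc1cc(OCc2ccccc2)cc(OCc2ccccc2)c1)Oc1c(F)c(F)c(F)c(F)c1F | intermediate
9 | pentafluorophenyl (2R,3S)-2-[3,5-bis(benzyloxy)phenyl]-3-{3-(benzyloxy)-5-[(triisopropylsilyl)oxy]phenyl}pent-4-enoate | O=C(Oc1c(F)c(F)c(F)c(F)c1F)[C@@H](c1cc(OCc2ccccc2)cc(OCc2ccccc2)c1)[C@@H](c1cc(OCc2ccccc2)cc(O[Si](C(C)C)(C(C)C)C(C)C)c1)C=C | intermediate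
10 | (2R,3S)-2-[3,5-bis(benzyloxy)phenyl]-3-{3-(benzyloxy)-5-[(triisopropylsilyl)oxy]phenyl}-N-methoxy-N-methylpent-4-enamide | CON(C)C(=O)[C@@H](c1cc(OCc2ccccc2)cc(OCc2ccccc2)c1)[C@@H](c1cc(OCc2ccccc2)cc(O[Si](C(C)C)(C(C)C)C(C)C)c1)C=C | intermediate
11 | (2R,3S)-2-[3,5-bis(benzyloxy)phenyl]-3-{3-(benzyloxy)-5-[(triisopropylsilyl)oxy]phenyl}-N-methoxy-N-methyl-4-oxobutanamide | CON(C)C(=O)[C@@H](c1cc(OCc2ccccc2)cc(OCc2ccccc2)c1)[C@@H](c1cc(OCc2ccccc2)cc(O[Si](C(C)C)(C(C)C)C(C)C)c1)C=O | intermediate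
12 | 4-(benzyloxy)phenylmagnesium bromide | Br[Mg]c1ccc(OCc2ccccc2)cc1 | starting material
13 | (2R,3S)-1,4-bis[4-(benzyloxy)phenyl]-2-[3,5-bis(benzyloxy)phenyl]-3-{3-(benzyloxy)-5-[(triisopropylsilyl)oxy]phenyl}-4-hydroxybutan-1-one, C4 epimers | O=C(c1ccc(OCc2ccccc2)cc1)[C@@H](c1cc(OCc2ccccc2)cc(OCc2ccccc2)c1)[C@@H](c1cc(OCc2ccccc2)cc(O[Si](C(C)C)(C(C)C)C(C)C)c1)C(O)c1ccc(OCc2ccccc2)cc1 | intermediate
14 | (2R,3S)-1,4-bis[4-(benzyloxy)phenyl]-2-[3,5-bis(benzyloxy)phenyl]-3-{3-(benzyloxy)-5-[(triisopropylsilyl)oxy]phenyl}butane-1,4-diol, C1 and C4 epimers | OC(c1ccc(OCc2ccccc2)cc1)[C@@H](c1cc(OCc2ccccc2)cc(OCc2ccccc2)c1)[C@@H](c1cc(OCc2ccccc2)cc(O[Si](C(C)C)(C(C)C)C(C)C)c1)C(O)c1ccc(OCc2ccccc2)cc1 | intermediate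
15 | (2R,3S,4R,5S)-2,5-bis[4-(benzyloxy)phenyl]-4-[3,5-bis(benzyloxy)phenyl]-3-{3-(benzyloxy)-5-[(triisopropylsilyl)oxy]phenyl}oxolane | CC(C)[Si](Oc1cc(OCc2ccccc2)cc(c1)[C@@H]1[C@H](c2cc(OCc3ccccc3)cc(OCc3ccccc3)c2)[C@@H](c2ccc(OCc3ccccc3)cc2)O[C@H]1c1ccc(OCc2ccccc2)cc1)(C(C)C)C(C)C | intermediate
16 | 3-(benzyloxy)-5-{(2R,3S,4R,5S)-2,5-bis[4-(benzyloxy)phenyl]-4-[3,5-bis(benzyloxy)phenyl]oxolan-3-yl}phenol | Oc1cc(OCc2ccccc2)cc(c1)[C@@H]1[C@H](c2cc(OCc3ccccc3)cc(OCc3ccccc3)c2)[C@@H](c2ccc(OCc3ccccc3)cc2)O[C@H]1c1ccc(OCc2ccccc2)cc1 | intermediate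
17 | 2-(benzyloxy)-6-{(2R,3S,4R,5S)-2,5-bis[4-(benzyloxy)phenyl]-4-[3,5-bis(benzyloxy)phenyl]oxolan-3-yl}cyclohexa-2,5-diene-1,4-dione | O=C1C=C(OCc2ccccc2)C(=O)C(=C1)[C@@H]1[C@H](c2cc(OCc3ccccc3)cc(OCc3ccccc3)c2)[C@@H](c2ccc(OCc3ccccc3)cc2)O[C@H]1c1ccc(OCc2ccccc2)cc1 | intermediate
18 | 3-(benzyloxy)-2-hydroxybenzaldehyde | O=Cc1cccc(OCc2ccccc2)c1O | starting material
19 | 3-(benzyloxy)-5-bromo-2-hydroxybenzaldehyde | O=Cc1cc(Br)cc(OCc2ccccc2)c1O | intermediate
20 | 4-(benzyloxy)benzyl chloride | ClCc1ccc(OCc2ccccc2)cc1 | starting material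
21 | 3-(benzyloxy)-2-{[4-(benzyloxy)phenyl]methoxy}-5-bromobenzaldehyde | O=Cc1cc(Br)cc(OCc2ccccc2)c1OCc1ccc(OCc2ccccc2)cc1 | intermediate
22 | 1-bromo-3,5-bis(benzyloxy)benzene | Brc1cc(OCc2ccccc2)cc(OCc2ccccc2)c1 | starting material
23 | 3,5-bis(benzyloxy)phenylmagnesium bromide | Br[Mg]c1cc(OCc2ccccc2)cc(OCc2ccccc2)c1 | intermediate
24 | [3,5-bis(benzyloxy)phenyl][3-(benzyloxy)-2-{[4-(benzyloxy)phenyl]methoxy}-5-bromophenyl]methanol, racemic | OC(c1cc(OCc2ccccc2)cc(OCc2ccccc2)c1)c1cc(Br)cc(OCc2ccccc2)c1OCc1ccc(OCc2ccccc2)cc1 | intermediate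
25 | [3,5-bis(benzyloxy)phenyl][3-(benzyloxy)-2-{[4-(benzyloxy)phenyl]methoxy}-5-bromophenyl]methanone | O=C(c1cc(OCc2ccccc2)cc(OCc2ccccc2)c1)c1cc(Br)cc(OCc2ccccc2)c1OCc1ccc(OCc2ccccc2)cc1 | intermediate
26 | hydrazone of 25 | NN=C(c1cc(OCc2ccccc2)cc(OCc2ccccc2)c1)c1cc(Br)cc(OCc2ccccc2)c1OCc1ccc(OCc2ccccc2)cc1 | intermediate
27 | diazo compound from 26 (diaryldiazomethane) | [N-]=[N+]=C(c1cc(OCc2ccccc2)cc(OCc2ccccc2)c1)c1cc(Br)cc(OCc2ccccc2)c1OCc1ccc(OCc2ccccc2)cc1 | intermediate
28 | (2S,3R)-7-(benzyloxy)-2-[4-(benzyloxy)phenyl]-3-[3,5-bis(benzyloxy)phenyl]-5-bromo-2,3-dihydro-1-benzofuran (cis) | Brc1cc(OCc2ccccc2)c2c(c1)[C@@H](c1cc(OCc3ccccc3)cc(OCc3ccccc3)c1)[C@@H](c1ccc(OCc3ccccc3)cc1)O2 | intermediate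
29 | (2R,3R)-7-(benzyloxy)-2-[4-(benzyloxy)phenyl]-3-[3,5-bis(benzyloxy)phenyl]-5-bromo-2,3-dihydro-1-benzofuran (trans) | Brc1cc(OCc2ccccc2)c2c(c1)[C@@H](c1cc(OCc3ccccc3)cc(OCc3ccccc3)c1)[C@H](c1ccc(OCc3ccccc3)cc1)O2 | intermediate
30 | 4-acetoxystyrene | CC(=O)Oc1ccc(C=C)cc1 | starting material
31 | 4-[(E)-2-{(2R,3R)-7-(benzyloxy)-2-[4-(benzyloxy)phenyl]-3-[3,5-bis(benzyloxy)phenyl]-2,3-dihydro-1-benzofuran-5-yl}ethenyl]phenyl acetate | CC(=O)Oc1ccc(/C=C/c2cc(OCc3ccccc3)c3c(c2)[C@@H](c2cc(OCc4ccccc4)cc(OCc4ccccc4)c2)[C@H](c2ccc(OCc4ccccc4)cc2)O3)cc1 | intermediate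
32 | 4-[(E)-2-{(2R,3R)-7-(benzyloxy)-2-[4-(benzyloxy)phenyl]-3-[3,5-bis(benzyloxy)phenyl]-2,3-dihydro-1-benzofuran-5-yl}ethenyl]phenol | Oc1ccc(/C=C/c2cc(OCc3ccccc3)c3c(c2)[C@@H](c2cc(OCc4ccccc4)cc(OCc4ccccc4)c2)[C@H](c2ccc(OCc4ccccc4)cc2)O3)cc1 | intermediate
33 | hydroquinone para-quinone methide: 2-benzyloxy-6-(oxolan-3-yl)hydroquinone bearing at C5 the (S)-CH(aryl A)–CH=(4-oxocyclohexa-2,5-dienylidene) unit | Oc1cc(OCc2ccccc2)c(O)c([C@@H]2[C@H](c3cc(OCc4ccccc4)cc(OCc4ccccc4)c3)[C@@H](c3ccc(OCc4ccccc4)cc3)O[C@H]2c2ccc(OCc3ccccc3)cc2)c1[C@@H](C=C1C=CC(=O)C=C1)c1cc(OCc2ccccc2)c2c(c1)[C@@H](c1cc(OCc3ccccc3)cc(OCc3ccccc3)c1)[C@H](c1ccc(OCc3ccccc3)cc1)O2 | intermediate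
34 | nona-O-benzyl-5-hydroxy derivative of the target: (2S,3S)-dihydrobenzofuran 1 with free 4-hydroxyphenyl at C2, free OH at C5, OBn at C6, the (2R,3S,4R,5S)-oxolan-3-yl group at C4 and the (2R,3R)-dihydrobenzofuran-2-5-yl group at C3 | Oc1ccc([C@H]2Oc3cc(OCc4ccccc4)c(O)c([C@@H]4[C@H](c5cc(OCc6ccccc6)cc(OCc6ccccc6)c5)[C@@H](c5ccc(OCc6ccccc6)cc5)O[C@H]4c4ccc(OCc5ccccc5)cc4)c3[C@@H]2c2cc(OCc3ccccc3)c3c(c2)[C@@H](c2cc(OCc4ccccc4)cc(OCc4ccccc4)c2)[C@H](c2ccc(OCc4ccccc4)cc2)O3)cc1 | intermediate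
35 | deca-O-benzyl-5-hydroxy derivative of the target (as 34, ring P1 as benzyl ether) | c7ccccc7COc1ccc([C@H]2Oc3cc(OCc4ccccc4)c(O)c([C@@H]4[C@H](c5cc(OCc6ccccc6)cc(OCc6ccccc6)c5)[C@@H](c5ccc(OCc6ccccc6)cc5)O[C@H]4c4ccc(OCc5ccccc5)cc4)c3[C@@H]2c2cc(OCc3ccccc3)c3c(c2)[C@@H](c2cc(OCc4ccccc4)cc(OCc4ccccc4)c2)[C@H](c2ccc(OCc4ccccc4)cc2)O3)cc1 | intermediate
36 | C5 trifluoromethanesulfonate of 35 | c7ccccc7COc1ccc([C@H]2Oc3cc(OCc4ccccc4)c(OS(=O)(=O)C(F)(F)F)c([C@@H]4[C@H](c5cc(OCc6ccccc6)cc(OCc6ccccc6)c5)[C@@H](c5ccc(OCc6ccccc6)cc5)O[C@H]4c4ccc(OCc5ccccc5)cc4)c3[C@@H]2c2cc(OCc3ccccc3)c3c(c2)[C@@H](c2cc(OCc4ccccc4)cc(OCc4ccccc4)c2)[C@H](c2ccc(OCc4ccccc4)cc2)O3)cc1 | intermediate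
37 | deca-O-benzyl derivative of the target | c7ccccc7COc1ccc([C@H]2Oc3cc(OCc4ccccc4)cc([C@@H]4[C@H](c5cc(OCc6ccccc6)cc(OCc6ccccc6)c5)[C@@H](c5ccc(OCc6ccccc6)cc5)O[C@H]4c4ccc(OCc5ccccc5)cc4)c3[C@@H]2c2cc(OCc3ccccc3)c3c(c2)[C@@H](c2cc(OCc4ccccc4)cc(OCc4ccccc4)c2)[C@H](c2ccc(OCc4ccccc4)cc2)O3)cc1 | intermediate
38 | target | Oc1ccc([C@H]2Oc3cc(O)cc([C@@H]4[C@H](c5cc(O)cc(O)c5)[C@@H](c5ccc(O)cc5)O[C@H]4c4ccc(O)cc4)c3[C@@H]2c2cc(O)c3c(c2)[C@@H](c2cc(O)cc(O)c2)[C@H](c2ccc(O)cc2)O3)cc1 | target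

**Step count and risks**

Total step count: 25. Longest linear sequence: 16 steps (steps 1–5, 7–12, 21–25).

Steps most likely to fail:

1. Step 21 (Proposed new method). The hindered alkoxyquinone may be activated too weakly by the phosphoric acid, so that C–C bond formation is slow and hydrogen transfer from the hydroxystilbene to the quinone competes. Facial selection may also be poor, because the catalyst must override two large chiral partners. The fallback uses known chemistry, sets out from 29 and 17 and comes back at 35. Suzuki coupling of 29 with (E)-2-ethoxyvinylboronic acid pinacol ester (Pd(PPh3)4, K3PO4) should give the (E)-2-ethoxyvinyl arene F1, and mild aqueous acid hydrolysis gives the arylacetaldehyde F2. Enamine-catalysed α-arylation of F2 with quinone 17 (a diarylprolinol silyl ether) attacks the same quinone carbon and, after hemiacetal formation, gives the 2-hydroxy-2,3-dihydrobenzofuran-5-ol lactol F3 with C3 set by the amine catalyst. Excess 12 opens the lactol to the hydroquinone benzylic alcohol F4. Catalytic acid then closes the ring through the 4-benzyloxybenzyl cation, trans to the C3 aryl group, and gives 35, so that step 22 is not needed.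

2. Step 10. The cationic closure may not converge: the two carbinol epimers may give a mixture at C2'/C5', and the benzylic cation may be captured by the neighbouring dialkoxyphenyl ring in a Friedel–Crafts reaction instead of by the hydroxyl. The fallback avoids carbocations, sets out from 11 and comes back at 15. 4-(Allyloxy)phenylmagnesium bromide in place of 12 should give the bis-allyl hydroxy ketone F5, and NaBH4/CeCl3·7H2O gives the bis-allyl diol F6. Pd(PPh3)4 with morpholine removes both allyl groups to give the bis-phenol diol F7. Warming F7 with a catalytic tertiary amine eliminates water to a para-quinone methide, which the remaining hydroxyl closes by a reversible oxa-1,6-addition to the bis-phenol oxolane F8 under thermodynamic control. Benzylation of the two phenols (BnBr, K2CO3, acetone) gives 15.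

3. Step 25. Hydrogenolysis of the benzylic ring C–O bonds of the two dihydrobenzofurans and the oxolane may compete with removal of the last benzyl ethers, or the reaction may stall at partly benzylated stages. The fallback sets out from 37 and comes back at 38: non-reductive debenzylation with BCl3 and pentamethylbenzene in CH2Cl2 at −78 °C, in which the benzyl cations are trapped by the scavenger. It makes no compound outside the list (none F0).

Further compounds
F1 | step 21 | (2R,3R)-7-(benzyloxy)-2-[4-(benzyloxy)phenyl]-3-[3,5-bis(benzyloxy)phenyl]-5-[(E)-2-ethoxyethenyl]-2,3-dihydro-1-benzofuran | CCO/C=C/c1cc(OCc2ccccc2)c2c(c1)[C@@H](c1cc(OCc3ccccc3)cc(OCc3ccccc3)c1)[C@H](c1ccc(OCc3ccccc3)cc1)O2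
F2 | step 21 | {(2R,3R)-7-(benzyloxy)-2-[4-(benzyloxy)phenyl]-3-[3,5-bis(benzyloxy)phenyl]-2,3-dihydro-1-benzofuran-5-yl}acetaldehyde | O=CCc1cc(OCc2ccccc2)c2c(c1)[C@@H](c1cc(OCc3ccccc3)cc(OCc3ccccc3)c1)[C@H](c1ccc(OCc3ccccc3)cc1)O2
F3 | step 21 | lactol: (3S)-6-(benzyloxy)-2,3-dihydro-1-benzofuran-2,5-diol carrying the oxolan-3-yl group at C4 and the dihydrobenzofuran-2-5-yl group at C3, C2 epimers | OC1Oc2cc(OCc3ccccc3)c(O)c([C@@H]3[C@H](c4cc(OCc5ccccc5)cc(OCc5ccccc5)c4)[C@@H](c4ccc(OCc5ccccc5)cc4)O[C@H]3c3ccc(OCc4ccccc4)cc3)c2[C@@H]1c1cc(OCc2ccccc2)c2c(c1)[C@@H](c1cc(OCc3ccccc3)cc(OCc3ccccc3)c1)[C@H](c1ccc(OCc3ccccc3)cc1)O2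
F4 | step 21 | hydroquinone benzylic alcohol: 33 with the quinone methide replaced by CH(OH)[4-(benzyloxy)phenyl], carbinol epimers | Oc1cc(OCc2ccccc2)c(O)c([C@@H]2[C@H](c3cc(OCc4ccccc4)cc(OCc4ccccc4)c3)[C@@H](c3ccc(OCc4ccccc4)cc3)O[C@H]2c2ccc(OCc3ccccc3)cc2)c1[C@@H](C(O)c1ccc(OCc2ccccc2)cc1)c1cc(OCc2ccccc2)c2c(c1)[C@@H](c1cc(OCc3ccccc3)cc(OCc3ccccc3)c1)[C@H](c1ccc(OCc3ccccc3)cc1)O2
F5 | step 10 | (2R,3S)-1,4-bis[4-(allyloxy)phenyl]-2-[3,5-bis(benzyloxy)phenyl]-3-{3-(benzyloxy)-5-[(triisopropylsilyl)oxy]phenyl}-4-hydroxybutan-1-one, C4 epimers | O=C(c1ccc(OCC=C)cc1)[C@@H](c1cc(OCc2ccccc2)cc(OCc2ccccc2)c1)[C@@H](c1cc(OCc2ccccc2)cc(O[Si](C(C)C)(C(C)C)C(C)C)c1)C(O)c1ccc(OCC=C)cc1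
F6 | step 10 | corresponding bis-allyl butane-1,4-diol | OC(c1ccc(OCC=C)cc1)[C@@H](c1cc(OCc2ccccc2)cc(OCc2ccccc2)c1)[C@@H](c1cc(OCc2ccccc2)cc(O[Si](C(C)C)(C(C)C)C(C)C)c1)C(O)c1ccc(OCC=C)cc1
F7 | step 10 | corresponding bis(4-hydroxyphenyl) butane-1,4-diol | OC(c1ccc(O)cc1)[C@@H](c1cc(OCc2ccccc2)cc(OCc2ccccc2)c1)[C@@H](c1cc(OCc2ccccc2)cc(O[Si](C(C)C)(C(C)C)C(C)C)c1)C(O)c1ccc(O)cc1
F8 | step 10 | (2R,3S,4R,5S)-2,5-bis(4-hydroxyphenyl)-4-[3,5-bis(benzyloxy)phenyl]-3-{3-(benzyloxy)-5-[(triisopropylsilyl)oxy]phenyl}oxolane | CC(C)[Si](Oc1cc(OCc2ccccc2)cc(c1)[C@@H]1[C@H](c2cc(OCc3ccccc3)cc(OCc3ccccc3)c2)[C@@H](c2ccc(O)cc2)O[C@H]1c1ccc(O)cc1)(C(C)C)C(C)C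
F0 | step 25 | none | none
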